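**Retrosynthetic overview**

1. Hydroazulene numbering used throughout: C1, C2 = CH2 of the five-membered ring; C3 = C(OH)(i-Pr); C3a = ring-fusion CH; C4 = CH–O(acyl); C5=C6(CH3); C7, C8 = CH2; C8a = C(CH3). The 4-hydroxybenzoate (carried as its acetate) is attached last, and the C4 carbinol is re-set from the C4 ketone by hydride delivery from the C3 hydroxyl.
2. Key disconnection: the five-membered ring is opened at C2–C3 (aldol, after adding a CO2Me group at C2 that is later removed by decarboxylation) and at C1–C8a (radical conjugate addition). This gives a monocyclic 7-methylidene-cycloheptenyl isopropyl ketone and methyl acrylate.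
3. Enabling feature: C8a is a fully substituted ring carbon carrying CH3, joined through exactly two CH2 groups (C1, C2) to the tertiary carbinol C3 inside the five-membered ring. C8a–CH3 is therefore the hydrogen-atom adduct of an exocyclic methylene, C1–C2 an acrylate unit and C3–OH a former ketone.
4. The seven-membered ring comes from ring-closing metathesis (C5=C6) of an acyclic syn aldol of acrolein with a dienyl isopropyl ketone, made from 2,5-dimethylhexa-1,5-diene and the Weinreb amide of isobutyric acid.
5. Ring order: seven-membered ring first (metathesis), five-membered ring second (annulation). The C3a stereocentre from the aldol controls C8a and C3, then C4; the C4 carbinol is deliberately made cis to the ketone side chain first and inverted at the end.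

Key step: step 4

Assumption: the Z enol borinate made in step 2 with (−)-Ipc2BOTf (ligands from (+)-α-pinene) is taken to attack the si face of acrolein, the sense shown by allyl transfer from the same boron fragment; if the enolate shows the opposite sense, the reagent from (−)-α-pinene is used and nothing else changes.

**Step 1**
Reactants: 1 2,5-dimethylhexa-1,5-diene; 2 N-methoxy-N,2-dimethylpropanamide
Product: 4 2,8-dimethyl-5-methylidenenon-8-en-3-one, via allyllithium 3 (not isolated)
Conditions: 1 (3 equiv), n-BuLi, TMEDA, hexane, 0 °C to rt; then 2, THF, −78 °C; sat. aq. NH4Cl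
Reagents that add atoms: none
Why: Kinetic allylic lithiation of the 2-methylalk-1-ene unit occurs at the methyl group and gives a 2-substituted allyllithium with two equivalent termini, whose acylation by the Weinreb amide (Weinreb ketone synthesis) stops at the chelated tetrahedral adduct, so the non-conjugated ketone is released only on quench and no stereocentre is formed.

**Step 2**
Reactants: 4 2,8-dimethyl-5-methylidenenon-8-en-3-one; 5 acrolein
Product: 7 (4S,5R)-5-hydroxy-2-methyl-4-(6-methylhepta-1,6-dien-2-yl)hept-6-en-3-one, via Z enol borinate 6 (not isolated)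
Conditions: (−)-Ipc2BOTf, i-Pr2NEt, CH2Cl2, −78 °C; then 5, −78 to −20 °C; then H2O2, MeOH, pH 7 phosphate buffer, 0 °C
Reagents that add atoms: none
Why: Boron-mediated syn aldol reaction through a Zimmerman–Traxler chair: enolisation at the more acidic allylic CH2 gives the Z enol borinate, the Z geometry sets the 4,5-syn relation, and the isopinocampheyl ligands direct attack to the si face of acrolein, which fixes (5R) and therefore (4S).

**Step 3**
Reactants: 7 (4S,5R)-5-hydroxy-2-methyl-4-(6-methylhepta-1,6-dien-2-yl)hept-6-en-3-one
Product: 8 1-[(1S,2R)-2-hydroxy-4-methyl-7-methylidenecyclohept-3-en-1-yl]-2-methylpropan-1-one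
Conditions: second-generation Grubbs catalyst (H2IMes)(PCy3)Cl2Ru=CHPh (5 mol %), 1,4-benzoquinone (10 mol %), CH2Cl2 (5 mM), 40 °C
Reagents that add atoms: none
Why: Ring-closing metathesis between the vinyl carbinol and the remote isopropenyl group gives the trisubstituted cycloheptene (the other 1,1-disubstituted alkene could only close a cyclobutene and stays as the exocyclic methylidene), with benzoquinone suppressing ruthenium hydride alkene migration; no stereocentre is formed or touched.

**Step 4**
Reactants: 8 1-[(1S,2R)-2-hydroxy-4-methyl-7-methylidenecyclohept-3-en-1-yl]-2-methylpropan-1-one; 9 methyl acrylate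
Product: 12 methyl (2S,3R,3aS,4R,8aS)-3,4-dihydroxy-6,8a-dimethyl-3-(propan-2-yl)-1,2,3,3a,4,7,8,8a-octahydroazulene-2-carboxylate, via tertiary radical 10 (not isolated), via iron ester enolate 11 (not isolated)
Conditions: 9 (3 equiv), Fe(acac)3 (30 mol %), PhSiH3, EtOH/(CH2OH)2, 0 °C to rt
Reagents that add atoms: none
Why: An iron hydride made from Fe(acac)3 and PhSiH3 transfers a hydrogen atom to the methylidene carbon of 8, the tertiary radical 10 adds to methyl acrylate (Giese addition, C1–C8a bond), divalent iron reduces the α-ester radical to enolate 11, and 11 adds to the isopropyl ketone (aldol, C2–C3 bond), which closes the five-membered ring. The closest known reaction type is the iron hydride hydrogen-atom-transfer radical conjugate addition–aldol (radical–polar crossover) annulation of two unsaturated carbonyl compounds. The ring closes in the 5-(enolexo)-exo-trig mode and is trans-fused. C8a is set by approach of the acrylate anti to the neighbouring isobutyryl group, which allylic strain with the methyl-bearing radical centre holds pseudoaxial while its cis hydroxyl sits pseudoequatorial and leaves the other face open; C3 is set by the ketone rotamer that eclipses the isopropyl group with the C3a hydrogen and turns the carbonyl oxygen towards C4, so the new hydroxyl is cis to the C8a methyl; C2 is set cis to that hydroxyl by the iron-bridged closed transition state and is erased in step 6. The step needs hydrogen-atom transfer to the 1,1-disubstituted exocyclic alkene and not to the trisubstituted ring alkene, secured by the higher rate for the less hindered terminal alkene, and it needs aldol closure to outrun protonation of 11, secured by intramolecularity and by trivalent iron binding both enolate and ketone.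

**Step 5**
Reactants: 12 methyl (2S,3R,3aS,4R,8aS)-3,4-dihydroxy-6,8a-dimethyl-3-(propan-2-yl)-1,2,3,3a,4,7,8,8a-octahydroazulene-2-carboxylate
Product: 13 (2S,3R,3aS,4R,8aS)-3,4-dihydroxy-6,8a-dimethyl-3-(propan-2-yl)-1,2,3,3a,4,7,8,8a-octahydroazulene-2-carboxylic acid
Conditions: LiOH·H2O, THF/MeOH/H2O, rt; then 1 M HCl to pH 3, 0 °C
Reagents that add atoms: lithium hydroxide, [Li+].[OH-]
Why: Saponification of the methyl ester; the carboxylate and the tertiary alkoxide are poor partners for retro-aldol cleavage, so the ring stereocentres should be kept.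

**Step 6**
Reactants: 13 (2S,3R,3aS,4R,8aS)-3,4-dihydroxy-6,8a-dimethyl-3-(propan-2-yl)-1,2,3,3a,4,7,8,8a-octahydroazulene-2-carboxylic acid
Product: 14 (3R,3aS,4R,8aS)-6,8a-dimethyl-3-(propan-2-yl)-1,2,3,3a,4,7,8,8a-octahydroazulene-3,4-diol
Conditions: 9-mesityl-10-phenylacridinium tetrafluoroborate (5 mol %), (PhS)2 (10 mol %), i-Pr2NEt (20 mol %), CF3CH2OH, 450 nm LEDs, rt
Reagents that add atoms: none
Why: Photoredox hydrodecarboxylation: the excited acridinium oxidises the carboxylate, loss of CO2 gives a secondary radical at C2 that takes a hydrogen atom from thiophenol, which erases the temporary C2 stereocentre and leaves the others untouched.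

**Step 7**
Reactants: 14 (3R,3aS,4R,8aS)-6,8a-dimethyl-3-(propan-2-yl)-1,2,3,3a,4,7,8,8a-octahydroazulene-3,4-diol
Product: 15 (3R,3aR,8aS)-3-hydroxy-6,8a-dimethyl-3-(propan-2-yl)-1,2,3,3a,8,8a-hexahydroazulen-4(7H)-one
Conditions: Dess–Martin periodinane, pyridine, CH2Cl2, 0 °C
Reagents that add atoms: none
Why: Dess–Martin oxidation of the secondary allylic alcohol (the tertiary alcohol cannot be oxidised) removes the relay stereocentre at C4 and gives the enone, with pyridine buffering to protect C3a from enolisation and the β-hydroxy ketone from retro-aldol cleavage.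

**Step 8**
Reactants: 15 (3R,3aR,8aS)-3-hydroxy-6,8a-dimethyl-3-(propan-2-yl)-1,2,3,3a,8,8a-hexahydroazulen-4(7H)-one
Product: 16 (3R,3aS,4S,8aS)-6,8a-dimethyl-3-(propan-2-yl)-1,2,3,3a,4,7,8,8a-octahydroazulene-3,4-diol
Conditions: Me4NBH(OAc)3, MeCN/AcOH (1:1), −30 °C
Reagents that add atoms: none
Why: Evans–Saksena hydroxyl-directed reduction: the C3 hydroxyl, which lies on the β face, binds boron and delivers hydride to the C4 carbonyl through a six-membered transition state from that same face, so the new hydroxyl should be α (4S, cis to the C3a hydrogen) and the enone is reduced 1,2.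

**Step 9**
Reactants: 16 (3R,3aS,4S,8aS)-6,8a-dimethyl-3-(propan-2-yl)-1,2,3,3a,4,7,8,8a-octahydroazulene-3,4-diol; 17 4-acetoxybenzoic acid
Product: 18 (3R,3aS,4S,8aS)-3-hydroxy-6,8a-dimethyl-3-(propan-2-yl)-1,2,3,3a,4,7,8,8a-octahydroazulen-4-yl 4-acetoxybenzoate
Conditions: DCC, DMAP (cat.), CH2Cl2, 0 °C to rt
Reagents that add atoms: none
Why: Steglich esterification should acylate only the secondary allylic hydroxyl because the tertiary C3 hydroxyl next to the isopropyl group is too hindered; the C–O bond at C4 is not broken, so its configuration is retained.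

**Step 10**
Reactants: 18 (3R,3aS,4S,8aS)-3-hydroxy-6,8a-dimethyl-3-(propan-2-yl)-1,2,3,3a,4,7,8,8a-octahydroazulen-4-yl 4-acetoxybenzoate
Product: 19 (3R,3aS,4S,8aS)-3-hydroxy-6,8a-dimethyl-3-(propan-2-yl)-1,2,3,3a,4,7,8,8a-octahydroazulen-4-yl 4-hydroxybenzoate
Conditions: pyrrolidine, CH2Cl2, 0 °C to rt
Reagents that add atoms: none
Why: Aminolysis of the aryl acetate by pyrrolidine is far faster than attack on the hindered secondary aroyl ester, so the phenol should be freed without acyl loss or migration.

**Compound list**

1 | 2,5-dimethylhexa-1,5-diene | C=C(C)CCC(C)=C | starting material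
2 | N-methoxy-N,2-dimethylpropanamide | CC(C)C(=O)N(C)OC | starting material
3 | (5-methyl-2-methylidenehex-5-en-1-yl)lithium | [Li]CC(=C)CCC(C)=C | intermediate
4 | 2,8-dimethyl-5-methylidenenon-8-en-3-one | CC(C)C(=O)CC(=C)CCC(C)=C | intermediate
5 | acrolein (prop-2-enal) | C=CC=O | starting material
6 | Z enol diisopinocampheylborinate of 4 | CC(C)/C(OB([C@@H]1C[C@@H]2C[C@H]([C@H]1C)C2(C)C)[C@@H]1C[C@@H]2C[C@H]([C@H]1C)C2(C)C)=C/C(=C)CCC(C)=C | intermediate
7 | (4S,5R)-5-hydroxy-2-methyl-4-(6-methylhepta-1,6-dien-2-yl)hept-6-en-3-one | C=C[C@@H](O)[C@@H](C(=O)C(C)C)C(=C)CCC(C)=C | intermediate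
8 | 1-[(1S,2R)-2-hydroxy-4-methyl-7-methylidenecyclohept-3-en-1-yl]-2-methylpropan-1-one | CC1=C[C@@H](O)[C@@H](C(=O)C(C)C)C(=C)CC1 | intermediate
9 | methyl acrylate | C=CC(=O)OC | starting material
10 | tertiary ring radical formed by hydrogen-atom addition to the methylidene carbon of 8 | CC1=C[C@@H](O)[C@@H](C(=O)C(C)C)[C](C)CC1 | intermediate
11 | iron-bound ester enolate from addition of 10 to 9 (drawn as the free enolate) | CC1=C[C@@H](O)[C@@H](C(=O)C(C)C)[C@](C)(CC=C([O-])OC)CC1 | intermediate
12 | methyl (2S,3R,3aS,4R,8aS)-3,4-dihydroxy-6,8a-dimethyl-3-(propan-2-yl)-1,2,3,3a,4,7,8,8a-octahydroazulene-2-carboxylate | CC1=C[C@@H](O)[C@@H]2[C@@](C)(CC1)C[C@H](C(=O)OC)[C@@]2(O)C(C)C | intermediate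
13 | (2S,3R,3aS,4R,8aS)-3,4-dihydroxy-6,8a-dimethyl-3-(propan-2-yl)-1,2,3,3a,4,7,8,8a-octahydroazulene-2-carboxylic acid | CC1=C[C@@H](O)[C@@H]2[C@@](C)(CC1)C[C@H](C(=O)O)[C@@]2(O)C(C)C | intermediate
14 | (3R,3aS,4R,8aS)-6,8a-dimethyl-3-(propan-2-yl)-1,2,3,3a,4,7,8,8a-octahydroazulene-3,4-diol | CC1=C[C@@H](O)[C@@H]2[C@@](C)(CC1)CC[C@@]2(O)C(C)C | intermediate
15 | (3R,3aR,8aS)-3-hydroxy-6,8a-dimethyl-3-(propan-2-yl)-1,2,3,3a,8,8a-hexahydroazulen-4(7H)-one | CC1=CC(=O)[C@@H]2[C@@](C)(CC1)CC[C@@]2(O)C(C)C | intermediate
16 | (3R,3aS,4S,8aS)-6,8a-dimethyl-3-(propan-2-yl)-1,2,3,3a,4,7,8,8a-octahydroazulene-3,4-diol | CC1=C[C@H](O)[C@@H]2[C@@](C)(CC1)CC[C@@]2(O)C(C)C | intermediate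
17 | 4-acetoxybenzoic acid | CC(=O)Oc1ccc(cc1)C(=O)O | starting material
18 | (3R,3aS,4S,8aS)-3-hydroxy-6,8a-dimethyl-3-(propan-2-yl)-1,2,3,3a,4,7,8,8a-octahydroazulen-4-yl 4-acetoxybenzoate | CC1=C[C@H](OC(=O)c2ccc(OC(C)=O)cc2)[C@@H]2[C@@](C)(CC1)CC[C@@]2(O)C(C)C | intermediate
19 | (3R,3aS,4S,8aS)-3-hydroxy-6,8a-dimethyl-3-(propan-2-yl)-1,2,3,3a,4,7,8,8a-octahydroazulen-4-yl 4-hydroxybenzoate | CC1=C[C@H](OC(=O)c2ccc(O)cc2)[C@@H]2[C@@](C)(CC1)CC[C@@]2(O)C(C)C | target

**Step count**

Total steps: 10. Longest linear sequence: 10 steps (1 to 19).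

**Three steps most likely to fail**

Step 4 (key step). What may go wrong: protonation of the iron ester enolate by the alcoholic medium, or retro-aldol opening of the trans-fused aldolate, so that the five-membered ring does not close; erosion of facial selectivity in the radical addition is a second concern. Fallback, setting out from 8 and coming back at 14: the hydrogen-atom-transfer Giese addition of 8 to methyl acrylate is run deliberately as a simple reductive coupling (Fe(acac)3, PhSiH3, EtOH) to give the uncyclised keto ester F1. Saponification with LiOH gives the keto acid F2. Barton iododecarboxylation (N-hydroxypyridine-2-thione, DCC; then CHI3, hν) shortens the chain by one carbon to the primary iodide F3. An intramolecular samarium Barbier reaction (SmI2, HMPA, THF, −78 °C) then closes the same C2–C3 bond by addition of the alkylsamarium to the isopropyl ketone, under the same rotamer control at C3. This returns to the route at 14 with no carboxyl group to remove, so steps 5 and 6 are skipped.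

Step 2. What may go wrong: insufficient or reversed enantiofacial selectivity of the hindered enol borinate towards acrolein, or polymerisation of acrolein before it is captured. Fallback, setting out from 4 and coming back at 7: an achiral syn aldol (n-Bu2BOTf, i-Pr2NEt, then acrolein) gives 7 as a racemate together with its (4R,5S) enantiomer F4. Kinetic resolution by lipase-catalysed acylation (Candida antarctica lipase B, vinyl acetate, hexane) converts the (5R) carbinol, the fast-reacting enantiomer by the usual empirical rule for secondary alcohols, into the acetate F5, which is separated from unreacted F4. Neutral lipase-catalysed methanolysis of F5 (avoiding base, which would trigger elimination) returns 7.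

Step 8. What may go wrong: slow exchange of the hindered tertiary hydroxyl onto boron, so that undirected intermolecular hydride delivery to the other face or acid-promoted dehydration of the β-hydroxy enone competes. Fallback, setting out from 14 and coming back at 18: the C4 carbinol of 14 is not oxidised but inverted directly by a Mitsunobu esterification with 17 (PPh3, DIAD, toluene, 0 °C to rt). The SN2 displacement at the allylic C4 carbon installs the aroyl ester with the required configuration in one operation, so steps 7, 8 and 9 are replaced and no new compound is formed on the way.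

**Further compounds**

F1 | step 4 | methyl 3-[6-hydroxy-1,4-dimethyl-7-(2-methylpropanoyl)cyclohept-4-en-1-yl]propanoate (1-methyl, 6-hydroxyl and 7-acyl all cis) | CC1=C[C@@H](O)[C@@H](C(=O)C(C)C)[C@](C)(CCC(=O)OC)CC1
F2 | step 4 | 3-[6-hydroxy-1,4-dimethyl-7-(2-methylpropanoyl)cyclohept-4-en-1-yl]propanoic acid (1-methyl, 6-hydroxyl and 7-acyl all cis) | CC1=C[C@@H](O)[C@@H](C(=O)C(C)C)[C@](C)(CCC(=O)O)CC1
F3 | step 4 | 1-[2-hydroxy-7-(2-iodoethyl)-4,7-dimethylcyclohept-3-en-1-yl]-2-methylpropan-1-one (7-methyl, 2-hydroxyl and 1-acyl all cis) | CC1=C[C@@H](O)[C@@H](C(=O)C(C)C)[C@](C)(CCI)CC1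
F4 | step 2 | (4R,5S)-5-hydroxy-2-methyl-4-(6-methylhepta-1,6-dien-2-yl)hept-6-en-3-one | C=C[C@H](O)[C@H](C(=O)C(C)C)C(=C)CCC(C)=C
F5 | step 2 | (3R,4S)-6-methyl-4-(6-methylhepta-1,6-dien-2-yl)-5-oxohept-1-en-3-yl acetate | C=C[C@@H](OC(C)=O)[C@@H](C(=O)C(C)C)C(=C)CCC(C)=C
F0 | step 8 | none | none
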